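**Retrosynthetic overview**

1. Target 15 comes from 14 by one global deprotection (four OBn, two OMOM); the three benzene rings and the E-stilbene are bought in with 1, 6 and 10.
2. 14 comes from o-quinone methide 11 and the benzylidene unit of 10: C2–C3 and O1–C2 are made in one chiral-sulfide-catalysed [4+1] annulation, which closes the only new ring and sets both stereocentres.
3. 11 comes from sulfone 9, from benzhydrol 8, from salicylaldehyde 5 plus aryl Grignard 7 (C3–aryl bond).
4. 5 comes from isorhapontigenin 1 by tris-MOM protection, ortho-lithiation/formylation between the two ring-B oxygens (C3a–C3 bond) and chelation-controlled removal of one MOM.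
5. Ring order: pre-formed arenes first, dihydrofuran ring last.

Assumption: 1, 6 and 10 are catalogue compounds; the catalyst (2S,5S)-2,5-dimethylthiolane (C[C@H]1CC[C@H](C)S1) is a known sulfide, not counted in the steps, and its sense of induction is taken by analogy with its benzylidene transfer to aldehydes (the antipode is equally accessible if the sense proves opposite).

**Step 1**
Reactants: 1 isorhapontigenin, (E)-5-[2-(4-hydroxy-3-methoxyphenyl)ethenyl]benzene-1,3-diol
Product: 2 (E)-1,3-bis(methoxymethoxy)-5-[2-(3-methoxy-4-(methoxymethoxy)phenyl)ethenyl]benzene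
Conditions: MOMCl (4 equiv), i-Pr2NEt (5 equiv), DMF, 0 °C → rt
Reagents that add atoms: chloromethyl methyl ether, COCCl
Why: Williamson-type acetal protection of all three phenols; MOM is chosen because two flanking OMOM groups direct the metalation in step 2.

**Step 2**
Reactants: 2 tris-MOM stilbene
Product: 4 2,6-bis(methoxymethoxy)-4-[(E)-2-(3-methoxy-4-(methoxymethoxy)phenyl)ethenyl]benzaldehyde, via aryllithium 3 (not isolated)
Conditions: n-BuLi (1.1 equiv), Et2O, 0 °C, 1.5 h; DMF (3 equiv), 0 °C → rt; H2O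
Reagents that add atoms: N,N-dimethylformamide, CN(C)C=O
Why: Directed ortho-metalation – the C–H between the two OMOM groups is the only doubly activated site, and in TMEDA-free ether n-BuLi is consumed by this directed deprotonation rather than by addition across the stilbene; DMF then formylates 3.

**Step 3**
Reactants: 4 bis-MOM aldehyde
Product: 5 2-hydroxy-6-(methoxymethoxy)-4-[(E)-2-(3-methoxy-4-(methoxymethoxy)phenyl)ethenyl]benzaldehyde
Conditions: MgBr2·OEt2 (1.3 equiv), CH2Cl2–Et2O, 0 °C → rt; H2O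
Reagents that add atoms: none
Why: Chelation-controlled Lewis-acid MOM cleavage – Mg(II) bridges the aldehyde oxygen and one ortho acetal, that MOM is lost, and the resulting magnesium phenoxide–aldehyde chelate turns the carbonyl away from the second ortho OMOM, which survives together with the unchelated guaiacyl OMOM.

**Step 4**
Reactants: 5 salicylaldehyde; 6 1-bromo-3,5-bis(benzyloxy)benzene
Product: 8 rac-2-{[3,5-bis(benzyloxy)phenyl](hydroxy)methyl}-3-(methoxymethoxy)-5-[(E)-2-(3-methoxy-4-(methoxymethoxy)phenyl)ethenyl]phenol, via arylmagnesium bromide 7 (not isolated)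
Conditions: 6, Mg, THF, 40 °C (2.2 equiv of 7); 5, THF, 0 °C → rt; H2O
Reagents that add atoms: none
Why: Grignard addition to an aldehyde – the first equivalent of 7 deprotonates the phenol, the second adds to the chelated formyl group; the carbinol centre is racemic and is erased at the quinone methide stage.

**Step 5**
Reactants: 8 benzhydrol
Product: 9 rac-2-{[3,5-bis(benzyloxy)phenyl](4-methylbenzenesulfonyl)methyl}-3-(methoxymethoxy)-5-[(E)-2-(3-methoxy-4-(methoxymethoxy)phenyl)ethenyl]phenol
Conditions: p-TolSO2H (1.5 equiv), CH2Cl2, rt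
Reagents that add atoms: p-toluenesulfinic acid, Cc1ccc(cc1)S(=O)O
Why: Acid-promoted SN1-type substitution – the o-hydroxybenzhydrol ionises (o-quinone methide/benzhydryl cation) and is trapped at sulfur by sulfinate, giving a bench-stable sulfone that releases the quinone methide under base; the weak acid leaves the MOM acetals and the stilbene alone.

**Step 6**
Reactants: 9 sulfone; 10 3,4-bis(benzyloxy)benzyl chloride
Product: 14 (2S,3S)-2-[3,4-bis(benzyloxy)phenyl]-3-[3,5-bis(benzyloxy)phenyl]-4-(methoxymethoxy)-6-[(E)-2-(3-methoxy-4-(methoxymethoxy)phenyl)ethenyl]-2,3-dihydro-1-benzofuran, via o-quinone methide 11 (not isolated), via sulfonium chloride 12 (not isolated), via sulfonium ylide 13 (not isolated)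
Conditions: (2S,5S)-2,5-dimethylthiolane (20 mol%), 10 (2.5 equiv), Cs2CO3 (3 equiv), 4 Å MS, MeCN, 0 °C → rt; 9 added over 8 h
Reagents that add atoms: none
Why: Proposed new method: a catalytic enantioselective sulfonium-ylide [4+1] annulation of an o-quinone methide – the sulfide is S-benzylated by 10 to 12, Cs2CO3 gives the semi-stabilised ylide 13 and, from 9 by E1cB loss of sulfinate, the quinone methide 11; 1,4-addition of 13 to the exocyclic carbon of 11 re-aromatises ring B and creates C3, then the phenoxide displaces the sulfide at the benzylic carbon (5-exo-tet, inversion) to close the ring and release the catalyst; the C2-symmetric sulfide exposes one face of the ylide carbon (fixing C2) and the anti addition mode that keeps the two aryl groups apart gives the 2,3-trans isomer, hence (2S,3S); slow addition of 9 keeps the phenoxide concentration low so that O-benzylation by 10 does not compete; the closest known reactions are the chiral-sulfide-catalysed benzyl halide/base epoxidation of aldehydes and the [4+1] annulation of o-quinone methides with carbonyl-stabilised sulfur ylides.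

**Step 7**
Reactants: 14 protected dihydrobenzofuran
Product: 15 (2S,3S)-2-(3,4-dihydroxyphenyl)-3-(3,5-dihydroxyphenyl)-6-[(E)-2-(4-hydroxy-3-methoxyphenyl)ethenyl]-2,3-dihydro-1-benzofuran-4-ol
Conditions: BCl3 (12 equiv), C6HMe5 (12 equiv), CH2Cl2, −78 °C; MeOH, −78 °C → rt
Reagents that add atoms: none
Why: Lewis-acid ether cleavage with a cation scavenger – BCl3 at −78 °C removes the four benzyl ethers (benzyl cations go to pentamethylbenzene) and the two MOM acetals, while the aryl methyl ether, the stilbene and both stereocentres are untouched at this temperature (a reversible C2–O ionisation could only return the trans isomer, C3 being unaffected).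

**Compound list**

1 | isorhapontigenin | COc1cc(/C=C/c2cc(O)cc(O)c2)ccc1O | starting material
2 | (E)-1,3-bis(methoxymethoxy)-5-[2-(3-methoxy-4-(methoxymethoxy)phenyl)ethenyl]benzene | COc1cc(/C=C/c2cc(OCOC)cc(OCOC)c2)ccc1OCOC | intermediate
3 | 2,6-bis(methoxymethoxy)-4-[(E)-2-(3-methoxy-4-(methoxymethoxy)phenyl)ethenyl]phenyllithium | COc1cc(/C=C/c2cc(OCOC)c([Li])c(OCOC)c2)ccc1OCOC | intermediate (not isolated)
4 | 2,6-bis(methoxymethoxy)-4-[(E)-2-(3-methoxy-4-(methoxymethoxy)phenyl)ethenyl]benzaldehyde | COc1cc(/C=C/c2cc(OCOC)c(C=O)c(OCOC)c2)ccc1OCOC | intermediate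
5 | 2-hydroxy-6-(methoxymethoxy)-4-[(E)-2-(3-methoxy-4-(methoxymethoxy)phenyl)ethenyl]benzaldehyde | COc1cc(/C=C/c2cc(O)c(C=O)c(OCOC)c2)ccc1OCOC | intermediate
6 | 1-bromo-3,5-bis(benzyloxy)benzene | Brc1cc(OCc2ccccc2)cc(OCc2ccccc2)c1 | starting material
7 | 3,5-bis(benzyloxy)phenylmagnesium bromide | Br[Mg]c1cc(OCc2ccccc2)cc(OCc2ccccc2)c1 | intermediate (not isolated)
8 | rac-2-{[3,5-bis(benzyloxy)phenyl](hydroxy)methyl}-3-(methoxymethoxy)-5-[(E)-2-(3-methoxy-4-(methoxymethoxy)phenyl)ethenyl]phenol | COc1cc(/C=C/c2cc(O)c(C(O)c3cc(OCc4ccccc4)cc(OCc4ccccc4)c3)c(OCOC)c2)ccc1OCOC | intermediate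
9 | rac-2-{[3,5-bis(benzyloxy)phenyl](4-methylbenzenesulfonyl)methyl}-3-(methoxymethoxy)-5-[(E)-2-(3-methoxy-4-(methoxymethoxy)phenyl)ethenyl]phenol | COc1cc(/C=C/c2cc(O)c(C(c3cc(OCc4ccccc4)cc(OCc4ccccc4)c3)S(=O)(=O)c3ccc(C)cc3)c(OCOC)c2)ccc1OCOC | intermediate
10 | 3,4-bis(benzyloxy)benzyl chloride | ClCc1ccc(OCc2ccccc2)c(OCc2ccccc2)c1 | starting material
11 | 6-[3,5-bis(benzyloxy)benzylidene]-5-(methoxymethoxy)-3-[(E)-2-(3-methoxy-4-(methoxymethoxy)phenyl)ethenyl]cyclohexa-2,4-dien-1-one (o-quinone methide) | COc1cc(/C=C/C2=CC(=O)C(=Cc3cc(OCc4ccccc4)cc(OCc4ccccc4)c3)C(OCOC)=C2)ccc1OCOC | intermediate (not isolated)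
12 | (2S,5S)-1-[3,4-bis(benzyloxy)benzyl]-2,5-dimethylthiolan-1-ium chloride | C[C@H]1CC[C@H](C)[S+]1Cc1ccc(OCc2ccccc2)c(OCc2ccccc2)c1.[Cl-] | intermediate (not isolated)
13 | (2S,5S)-2,5-dimethylthiolan-1-ium-1-yl [3,4-bis(benzyloxy)phenyl]methanide (sulfonium ylide) | C[C@H]1CC[C@H](C)[S+]1[CH-]c1ccc(OCc2ccccc2)c(OCc2ccccc2)c1 | intermediate (not isolated)
14 | (2S,3S)-2-[3,4-bis(benzyloxy)phenyl]-3-[3,5-bis(benzyloxy)phenyl]-4-(methoxymethoxy)-6-[(E)-2-(3-methoxy-4-(methoxymethoxy)phenyl)ethenyl]-2,3-dihydro-1-benzofuran | COc1cc(/C=C/c2cc(OCOC)c3c(c2)O[C@H](c2ccc(OCc4ccccc4)c(OCc4ccccc4)c2)[C@H]3c2cc(OCc3ccccc3)cc(OCc3ccccc3)c2)ccc1OCOC | intermediate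
15 | (2S,3S)-2-(3,4-dihydroxyphenyl)-3-(3,5-dihydroxyphenyl)-6-[(E)-2-(4-hydroxy-3-methoxyphenyl)ethenyl]-2,3-dihydro-1-benzofuran-4-ol | COc1cc(/C=C/c2cc(O)c3c(c2)O[C@H](c2ccc(O)c(O)c2)[C@H]3c2cc(O)cc(O)c2)ccc1O | target

**Totals**

Total step count: 7. Longest linear sequence: 7 steps (1 → 15); 6 and 10 enter as bought fragments.

**Three steps most likely to fail**

Step 6 (the proposed annulation). Catalyst turnover depends on S-benzylation by 10 keeping pace with consumption of 11, and the level of enantiocontrol on a quinone methide acceptor is untested. The fallback sets out from 9 (with 10) and comes back at 14. Chloride 10 is stirred with tetrahydrothiophene in acetone to give 1-[3,4-bis(benzyloxy)benzyl]thiolan-1-ium chloride F1. Sulfone 9, F1 and Cs2CO3 in MeCN then give, by the established base-mediated sulfur-ylide [4+1] annulation of sulfone-derived o-quinone methides, racemic trans-2-[3,4-bis(benzyloxy)phenyl]-3-[3,5-bis(benzyloxy)phenyl]-4-(methoxymethoxy)-6-[(E)-2-(3-methoxy-4-(methoxymethoxy)phenyl)ethenyl]-2,3-dihydro-1-benzofuran F2. Preparative SFC on a chiral stationary phase separates the enantiomers and delivers 14; this replaces asymmetric catalysis by resolution.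

Step 3 (removal of one of two equivalent ortho MOM groups). Over-cleavage or loss of the guaiacyl MOM would give mixtures. The fallback sets out from 4 and comes back at 5, and relies on selective protection instead of selective deprotection. All three acetals of 4 are exchanged off (cat. HCl, MeOH–THF, 40 °C) to give 2,6-dihydroxy-4-[(E)-2-(4-hydroxy-3-methoxyphenyl)ethenyl]benzaldehyde F3. MOMCl (2.1 equiv) and i-Pr2NEt in CH2Cl2 at 0 °C then protect the guaiacyl OH and one ortho OH; the other ortho OH is held back by its hydrogen bond to the aldehyde, which gives 5.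

Step 7 (one-pot removal of six groups with BCl3). The polyphenol, the benzylic C2–O bond and the guaiacyl methyl ether are all exposed to a strong Lewis acid. The fallback sets out from 14 and comes back at 15 in two stages of different mechanism. The two MOM acetals are first removed under protic conditions (cat. HCl, MeOH–THF, 40 °C) to give (2S,3S)-2-[3,4-bis(benzyloxy)phenyl]-3-[3,5-bis(benzyloxy)phenyl]-6-[(E)-2-(4-hydroxy-3-methoxyphenyl)ethenyl]-2,3-dihydro-1-benzofuran-4-ol F4. The benzyl ethers are then cleaved with the push–pull pair AlCl3/N,N-dimethylaniline (CH2Cl2, 0 °C → rt), in which the amine takes up the benzyl groups and aryl methyl ethers are spared, giving 15.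

**Further compounds**

F1 | step 6 | 1-[3,4-bis(benzyloxy)benzyl]thiolan-1-ium chloride | C1CC[S+](C1)Cc1ccc(OCc2ccccc2)c(OCc2ccccc2)c1.[Cl-]
F2 | step 6 | racemic trans-2-[3,4-bis(benzyloxy)phenyl]-3-[3,5-bis(benzyloxy)phenyl]-4-(methoxymethoxy)-6-[(E)-2-(3-methoxy-4-(methoxymethoxy)phenyl)ethenyl]-2,3-dihydro-1-benzofuran | COc1cc(/C=C/c2cc(OCOC)c3c(c2)O[C@H](c2ccc(OCc4ccccc4)c(OCc4ccccc4)c2)[C@H]3c2cc(OCc3ccccc3)cc(OCc3ccccc3)c2)ccc1OCOC.COc1cc(/C=C/c2cc(OCOC)c3c(c2)O[C@@H](c2ccc(OCc4ccccc4)c(OCc4ccccc4)c2)[C@@H]3c2cc(OCc3ccccc3)cc(OCc3ccccc3)c2)ccc1OCOC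
F3 | step 3 | 2,6-dihydroxy-4-[(E)-2-(4-hydroxy-3-methoxyphenyl)ethenyl]benzaldehyde | COc1cc(/C=C/c2cc(O)c(C=O)c(O)c2)ccc1O
F4 | step 7 | (2S,3S)-2-[3,4-bis(benzyloxy)phenyl]-3-[3,5-bis(benzyloxy)phenyl]-6-[(E)-2-(4-hydroxy-3-methoxyphenyl)ethenyl]-2,3-dihydro-1-benzofuran-4-ol | COc1cc(/C=C/c2cc(O)c3c(c2)O[C@H](c2ccc(OCc4ccccc4)c(OCc4ccccc4)c2)[C@H]3c2cc(OCc3ccccc3)cc(OCc3ccccc3)c2)ccc1O
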